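All runs are calculated for an exercise; scatter was added.

1. At early times the teal run shows 15.1% intermediate against 0.4% product at 0.833 min, so I read product as coming later, out of intermediate.

| flask | substrate | reagent | temperature | remark | time |
|---|---|---|---|---|---|
| teal | 0.034 M | 0.045 M | −30 °C | run made earlier |  |
| amber | 0.075 M | 0.045 M | 12 °C | run made earlier |  |
| violet | 0.050 M | 0.090 M | −30 °C | run made earlier |  |
| eta | 0.050 M | 0.0450 M | 0 °C |  | 3.0 min |
| zeta | 0.050 M | 0.0450 M | 50 °C |  | 3.0 min |
| gamma | 0.050 M | 0.0450 M | 25 °C |  | 3.0 min |
| epsilon | 0.050 M | 0.0450 M | −25 °C |  | 3.0 min |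

- teal (time / min: intermediate / %, product / %): 0.833: 15.1, 0.4; 1.33: 22.1, 0.4; 2.00: 29.4, 0.3; 3.00: 37.3, 0; 4.00: 42.6, 0.1; 6.00: 49.3, 0.7; 12.0: 54.7, 3.2
- amber (time / s: intermediate / %, product / %): 10.0: 37.2, 5.8; 12.0: 37.4, 6.7; 15.0: 36.0, 9.9; 20.0: 34.2, 11.4; 30.0: 29.7, 17.7; 50.0: 22.1, 27.6; 80.0: 15.0, 37.9
- violet (time / min: intermediate / %, product / %): 0.833: 27.2, 0; 3.00: 58.2, 0.5; 4.00: 63.4, 1.0; 6.00: 69.5, 1.5; 12.0: 71.6, 4.3

(each reading ± 0.3 percentage points)

- a reading or a percentage of product counts all its forms, free or not

* the flask with the highest amount of intermediate, in percent of the substrate charged ("all alike" if they lie within 1.5 percentage points) (eta / zeta / gamma / epsilon / all alike)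
* final intermediate, as a percentage of the substrate charged, in eta
* final intermediate, as a percentage of the substrate charged, in zeta
* final intermediate, as a percentage of the substrate charged, in gamma
* final intermediate, as a percentage of the substrate charged, in epsilon

2. I follow one molecule of intermediate and ask its chance per minute, k, of going on to product. That chance is the product gained, divided by the intermediate standing and the time. Late in the amber run, at 12 °C, the readings give 1.10 min⁻¹. Late in the violet run, at −30 °C, they give 0.00671 min⁻¹. I draw ln k as a straight line in temperature, which is rough.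

3. I fold temperature and time into one number, N = k·t. For eta it is 0.767. N is the number of lifetimes of intermediate, reckoned against the step to product, that fit into the time. Epsilon has 0.0369, gamma 15.9 and zeta 331. While N is small, product is about N times the intermediate at mid-time. On teal this gives 3.97% against the reading 3.2%, so the rule runs high.

4. One number is not enough. In zeta, an N of 331 makes the rule overshoot the charge, so I take the reagent, charged at 0.0450 M against 0.050 M of substrate, as the limiting reagent, with product capped near 90.0%. I commit to epsilon holding the most intermediate, with gamma and zeta near nothing.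

5. The forecast names epsilon: eta 33%, zeta 0%, gamma 0.5%, epsilon 42%, with epsilon “Still approaching equilibrium”.

6. The flasks give epsilon: eta 30.1%, zeta 0%, gamma 0.337%, epsilon 42.7%. The forecast holds.

    substrate + reagent ⇌ intermediate (K = 69.0 M⁻¹, k = 9.50 M⁻¹ s⁻¹, Ea = 52.0 kJ mol⁻¹, ΔH = 2.00 kJ mol⁻¹)
    intermediate → product (k = 0.0710 s⁻¹, Ea = 73.0 kJ mol⁻¹)
    crystals ⇌ product, rate k3*(cs3 - [product]) while solid is left; crystals form when [product] > cs3 (solubility = 18.0 mM, k = 0.420 s⁻¹)
    (constants at 25 °C)

From the coldest to the hottest flask the step to product speeds up by a factor of 3700, the making step by 350. In zeta, half of the making step's turnover is done by 0.496 s and of the step to product by 2.24 s. In eta, N times the 40.3% intermediate at 1.50 min gives 30.9%, against 32.7% product. Zeta holds 54.0% crystals, counted in its product, and they change nothing in its intermediate. The neighbour with 0.018 M reagent shares zeta's N, and its product stands at 36.0%, the cap being 36.0%.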